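**Retrosynthetic overview**
- Target 6 ⇒ dibromide 4, by cutting both aryl–prenyl C–C bonds (double linear-selective Negishi prenylation, done last).
- 4 ⇒ vinyl ester 2 + (R)-terpinen-4-ol 3, by cutting the acyl C–O bond of the tertiary ester (key step, new copper-alkoxide acyl transfer). The only stereocentre comes from 3 and is retained.
- 2 ⇒ 3,5-dibromo-4-methoxybenzoic acid 1 + vinyl acetate.
- No ring is formed: the benzene ring is that of 1 and the cyclohexene ring that of 3.

Assumption: commercial (−)-terpinen-4-ol (3) is the (R)-enantiomer in high but possibly incomplete optical purity; its er is measured by chiral GC before use.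

**Step 1**
Reactants: 1 3,5-dibromo-4-methoxybenzoic acid
Product: 2 ethenyl (vinyl) 3,5-dibromo-4-methoxybenzoate
Conditions: Pd(OAc)2 (5 mol%), KOH (10 mol%), vinyl acetate/THF 5:1, 25 °C, 24 h
Reagents that add atoms: vinyl acetate (ethenyl acetate), CC(=O)OC=C
Why: Transvinylation (vinyl interchange) catalysed by divalent palladium: carboxylate oxypalladation of vinyl acetate, then β-acetate elimination, driven by excess vinyl acetate; the aryl bromides are inert at room temperature and no stereocentre is involved.

**Step 2**
Reactants: 2 ethenyl 3,5-dibromo-4-methoxybenzoate; 3 (1R)-4-methyl-1-(propan-2-yl)cyclohex-3-en-1-ol, (R)-(−)-terpinen-4-ol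
Product: 4 (1R)-4-methyl-1-(propan-2-yl)cyclohex-3-en-1-yl 3,5-dibromo-4-methoxybenzoate
Conditions: CuMes (mesitylcopper, Mes = 2,4,6-Me3C6H2, 5 mol%), t-Bu-BOX (2,2'-(propane-2,2-diyl)bis[4-tert-butyl-4,5-dihydrooxazole], 6 mol%, antipode chosen for faster acylation of (R)-3), 3 (1.5 equiv), toluene, 0 to 23 °C, slow N2 sweep
Reagents that add atoms: none
Why: Proposed new method: enantiomer-selective acyl transfer from an enol ester to a tertiary homoallylic alcohol through a chiral monovalent-copper alkoxide. CuMes and 3 give the BOX-ligated copper alkoxide, which attacks the activated vinyl ester to give 4 and a copper ethenolate; the next molecule of 3 protonates it and acetaldehyde leaves, so no base is needed and free 3 has no uncatalysed pathway. The alkoxide can bind copper through O and η2 through its own ring alkene, so the two enantiomers form diastereomeric two-point chelates in the C2-symmetric ligand and the matched (R)-alkoxide is acylated faster, which upgrades the er of an excess of imperfectly pure 3. Only the O–H bond of 3 is broken, so the stereocentre is carried over with retention. Closest known reaction types: Cu(OTf)2–bis(oxazoline)-catalysed benzoylative kinetic resolution of 1,2-diols by chelation, asymmetric acyl transfer from vinyl benzoate by a dinuclear zinc alkoxide made from ZnEt2, and CuH–bisphosphine kinetic resolution of tertiary propargylic alcohols by Si–O coupling.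

**Step 3**
Reactants: 4 (1R)-4-methyl-1-(propan-2-yl)cyclohex-3-en-1-yl 3,5-dibromo-4-methoxybenzoate
Product: 6 (1R)-4-methyl-1-(propan-2-yl)cyclohex-3-en-1-yl 4-methoxy-3,5-bis(3-methylbut-2-en-1-yl)benzoate, via monoprenyl monobromo ester 5 (not isolated)
Conditions: Me2C=CHCH2ZnBr (3.0 equiv, from prenyl bromide, Zn dust, LiCl, THF, 0 °C), Pd(OAc)2 (4 mol%), CPhos (2-dicyclohexylphosphino-2',6'-bis(dimethylamino)biphenyl, 8 mol%), THF, 23 °C
Reagents that add atoms: prenylzinc bromide, CC(C)=CC[Zn]Br, made from prenyl bromide (1-bromo-3-methylbut-2-ene), CC(C)=CCBr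
Why: Linear-selective Negishi cross-coupling: with the bulky biarylphosphine, reductive elimination from the α-bound prenyl(aryl)palladium is faster than allyl transposition, so both bromides are replaced by unrearranged prenyl groups; the hindered tertiary ester, the ring alkene and the stereocentre are not touched.

**Compound list**
1 | 3,5-dibromo-4-methoxybenzoic acid | COc1c(Br)cc(C(=O)O)cc1Br | starting material
2 | ethenyl (vinyl) 3,5-dibromo-4-methoxybenzoate | COc1c(Br)cc(C(=O)OC=C)cc1Br | intermediate
3 | (1R)-4-methyl-1-(propan-2-yl)cyclohex-3-en-1-ol, (R)-(−)-terpinen-4-ol | O[C@@]1(C(C)C)CC=C(C)CC1 | starting material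
4 | (1R)-4-methyl-1-(propan-2-yl)cyclohex-3-en-1-yl 3,5-dibromo-4-methoxybenzoate | COc1c(Br)cc(C(=O)O[C@@]2(C(C)C)CC=C(C)CC2)cc1Br | intermediate
5 | (1R)-4-methyl-1-(propan-2-yl)cyclohex-3-en-1-yl 3-bromo-4-methoxy-5-(3-methylbut-2-en-1-yl)benzoate | COc1c(CC=C(C)C)cc(C(=O)O[C@@]2(C(C)C)CC=C(C)CC2)cc1Br | intermediate
6 | (1R)-4-methyl-1-(propan-2-yl)cyclohex-3-en-1-yl 4-methoxy-3,5-bis(3-methylbut-2-en-1-yl)benzoate | COc1c(CC=C(C)C)cc(C(=O)O[C@@]2(C(C)C)CC=C(C)CC2)cc1CC=C(C)C | target

**Totals**
Total steps: 3. Longest linear sequence: 3 (1 → 2 → 4 → 6).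

**Steps most likely to fail**

Step 2 (the proposed new step) is the riskiest.
- The hindered tertiary alkoxide may turn over slowly on copper.
- Which ligand antipode is matched to (R) cannot be predicted; one test run settles it (if recovered 3 is enriched in (R), the ligand tested is the mismatched one).
- The O/alkene chelate could undergo β-carbon elimination (retro-allylation) if warmed.
- If the design works with a selectivity factor near 10, a 90:10 lot of 3 would give 4 of about 98:2 er at full conversion of 2.

Fallback with known chemistry: it sets out from 3 and returns at 4. A lot of 3 of at least 98% ee (selected by chiral GC or enriched by preparative chiral chromatography) is deprotonated with n-BuLi in THF at −78 to 0 °C to give lithium (1R)-4-methyl-1-(propan-2-yl)cyclohex-3-en-1-olate F1. Vinyl ester 2 is added at −40 °C. The stoichiometric alkoxide attacks the activated enol ester irreversibly, lithium ethenolate leaves, and NH4Cl work-up gives 4 with retention. This gives no er upgrade.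

Step 3 is the next risk: branched (reverse-prenyl) isomers, an incomplete second coupling, or slow addition of the allylzinc to the ester.

Fallback with reversed polarity: it sets out from 4, passes through 5 and ends at 6. Br/Mg exchange on 4 with i-PrMgCl·LiCl (THF, −20 °C) gives {3-bromo-2-methoxy-5-[(1R)-4-methyl-1-(propan-2-yl)cyclohex-3-en-1-yloxycarbonyl]phenyl}magnesium chloride F2. Allylation with prenyl bromide and CuBr·SMe2 (10 mol%) gives 5 by SN2-type attack at the primary carbon. A second exchange on 5 at 0 °C gives {2-methoxy-3-(3-methylbut-2-en-1-yl)-5-[(1R)-4-methyl-1-(propan-2-yl)cyclohex-3-en-1-yloxycarbonyl]phenyl}magnesium chloride F3, and the same allylation gives 6.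

Step 1 is the least risky: incomplete exchange, or loss of the catalyst as palladium metal.

Fallback: it sets out from 1 and returns at 2. Acid 1 is converted with SOCl2 (cat. DMF, toluene, 70 °C) into 3,5-dibromo-4-methoxybenzoyl chloride F4. F4 is added at −78 °C to LiOCH=CH2 (lithium ethenolate, made by cleaving THF with n-BuLi at 25 °C). O-Acylation gives 2.

**Further compounds**
F1 | step 2 | lithium (1R)-4-methyl-1-(propan-2-yl)cyclohex-3-en-1-olate | [Li+].[O-][C@@]1(C(C)C)CC=C(C)CC1
F2 | step 3 | {3-bromo-2-methoxy-5-[(1R)-4-methyl-1-(propan-2-yl)cyclohex-3-en-1-yloxycarbonyl]phenyl}magnesium chloride | COc1c(Br)cc(C(=O)O[C@@]2(C(C)C)CC=C(C)CC2)cc1[Mg]Cl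
F3 | step 3 | {2-methoxy-3-(3-methylbut-2-en-1-yl)-5-[(1R)-4-methyl-1-(propan-2-yl)cyclohex-3-en-1-yloxycarbonyl]phenyl}magnesium chloride | COc1c(CC=C(C)C)cc(C(=O)O[C@@]2(C(C)C)CC=C(C)CC2)cc1[Mg]Cl
F4 | step 1 | 3,5-dibromo-4-methoxybenzoyl chloride | COc1c(Br)cc(C(=O)Cl)cc1Br
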